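The triple product holds 3 reagent for each starting material, so I began from what the charge could pay for and how much of the starting material would ever enter the chain.

the same everywhere: starting material 0.0010 M
- maple: reagent 3 mM; run made earlier
- flask: reagent 2.00 mM; time 40 min

maple run (percent of the starting material charged)

| time / min | starting material / % | first product / % |
|---|---|---|
| 0.250 | 62 | 14 |
| 0.833 | 31 | 18 |
| 1.33 | 20 | 17 |
| 2.00 | 12 | 14 |
| 3.00 | 6 | 8 |
| 4.00 | 4 | 5 |

(standard deviation of a reading: 1.5 percentage points)

- percentages count the starting material that a species holds: one homo dimer counts as two
- the numbers in the tables scatter by 1.5 percentage points (one standard deviation)
- reactions considered so far: reagent + triple product <-> tetra adduct; reagent + double product -> triple product; reagent + first product -> double product; starting material + reagent -> first product; 2 starting material -> homo dimer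

* amount of starting material at 40 min, in percent of the starting material charged
* amount of first product at 40 min, in percent of the starting material charged
* amount of double product at 40 min, in percent of the starting material charged
* amount of triple product at 40 min, in percent of the starting material charged

First I asked whether 40 min was long enough for the early steps. In the maple run the first product fell from 14 % to 5 % between 2.00 min and 4.00 min, a half-life of 1.35 min as read. The time of this flask is 29.6 such half-lives, so despite its smaller reagent charge I expected little starting material or first product at the end.

Next I asked what the reagent could carry. Its concentration over 3 times that of the starting material gave 66.7 %, the triple ceiling: the amount of triple product this reagent can pay for, as a share of the starting material charged.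

Then I asked how much would enter the chain of first product, double product, triple product and tetra adduct, and not go to homo dimer. At the first maple reading, first product stood at 14 % of the 38.0 % consumed, a reading of 36.8 % with any double product uncounted. That was an early reading from a flask with more reagent, and no bound on the final share, but it led me to expect a chain share below the ceiling in this flask, with starting material as the limiting reagent and spare reagent passing on to tetra adduct.

The forecast said “about 60% of the starting material ends as dimer, and about 40% enters the adduct chain”, and gave 0 % starting material, 0.3 % first product, 6 % double product and 20 % triple product.

The flask gave 0.0619 % starting material, 0.0992 % first product, 5.80 % double product and 35.0 % triple product, the triple product 15 percentage points above the forecast.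

    reagent + triple product ⇌ tetra adduct (K = 1800 L mol⁻¹, k = 15.0 L mol⁻¹ s⁻¹)
    reagent + double product → triple product (k = 2.80 L mol⁻¹ s⁻¹)
    reagent + first product → double product (k = 9.10 L mol⁻¹ s⁻¹)
    starting material + reagent → first product (k = 5.50 L mol⁻¹ s⁻¹)
    2 starting material → homo dimer (k = 8.60 L mol⁻¹ s⁻¹)

With homo dimer at 44.1 %, the chain in this flask held 55.8 %, below the ceiling of 66.7 %, and tetra adduct over triple product stood at 0.426, against 0.425 for the equilibrium constant times the free reagent. A further flask with 2.5 × 10⁻⁴ M starting material had a ceiling of 267 % and a chain of 83.6 %, and at 40.0 min it held 26.0 % triple product and 57.6 % tetra adduct.

The numbers in the tables stem from a simulated flask on assumed constants, noise included.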